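**Retrosynthetic overview**
1. Target 18 ⇒ boron-templated aldol (Pabon) of aryl aldehyde 14 with the half-curcuminoid 17 (from 15 + 16).
2. 14 ⇒ Pd(0) cis-1,4 opening of vinyl epoxide 12 by vanillin 13; 12 ⇒ face-selective epoxidation of α-turmerone 11.
3. 11 ⇒ NHC-catalysed (4+2) annulation of enoyl fluoride 7 with siloxydiene 9: the cyclohexene and a fused β-lactone (10) close in one operation, then CO2 is lost.
4. 7 ⇒ cross-metathesis (acrylic acid) of vinyl ketone 4 ⇒ Ir-catalysed asymmetric allylation of mesityl oxide enol silane 2 with crotyl carbonate 3 (sets the side-chain methyl centre).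
5. Ring order: carbocycle + β-lactone together (step 6; lactone extruded), then the epoxide (step 7; opened in step 8); both arenes are bought.

Assumption: the enol drawn in the target SMILES is the usual H-bonded tautomer of the 1,3-diketone; crotyl methyl carbonate 3 is taken as purchasable; for the chiral catalysts of steps 2 and 6 the antipode that gives the stated centre is used.
Locants used below: C1 = ring carbon carrying the aryl ether O in the target, C2=C3(CH3), C4 = carbinol carbon, C5 = CH2, C6 = ring carbon carrying the side chain, C7 = side-chain CH(CH3).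

**Step 1**
Reactants: 1 mesityl oxide (4-methylpent-3-en-2-one)
Product: 2 4-methyl-2-(trimethylsilyloxy)penta-1,3-diene
Conditions: LDA, THF, −78 °C; TMSCl, −78 °C → rt
Reagents that add atoms: chlorotrimethylsilane, C[Si](C)(C)Cl
Why: Kinetic deprotonation of the acetyl CH3 and O-silylation gives the cross-conjugated silyl enol ether (kinetic silyl enol ether formation); no stereocentre.

**Step 2**
Reactants: 2 4-methyl-2-(trimethylsilyloxy)penta-1,3-diene; 3 (E)-but-2-en-1-yl methyl carbonate
Product: 4 (6S)-2,6-dimethylocta-2,7-dien-4-one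
Conditions: [Ir(cod)Cl]2 (2 mol%), (Sa,Sc,Sc)-Feringa-type phosphoramidite (4 mol%; antipode that gives 6S), CsF, ZnF2, DME, 50 °C
Reagents that add atoms: none
Why: Ir-catalysed asymmetric allylic alkylation in which the fluoride-released enolate attacks the substituted terminus of the Ir–crotyl complex (branched product), the ligand fixing the new methyl-bearing centre as S.

**Step 3**
Reactants: 4 (6S)-2,6-dimethylocta-2,7-dien-4-one; 5 acrylic acid
Product: 6 (2E,4S)-4,8-dimethyl-6-oxonona-2,7-dienoic acid
Conditions: Hoveyda–Grubbs II (3 mol%), benzoquinone (10 mol%), CH2Cl2, 40 °C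
Reagents that add atoms: none
Why: Olefin cross-metathesis of the terminal alkene with acrylic acid gives the E-enoic acid, while the trisubstituted enone alkene is inert and the stereocentre is untouched.

**Step 4**
Reactants: 6 (2E,4S)-4,8-dimethyl-6-oxonona-2,7-dienoic acid
Product: 7 (2E,4S)-4,8-dimethyl-6-oxonona-2,7-dienoyl fluoride
Conditions: cyanuric fluoride (0.4 equiv), pyridine, CH2Cl2, −10 °C → rt; used crude
Reagents that add atoms: cyanuric fluoride, Fc1nc(F)nc(F)n1
Why: Acid-to-acyl-fluoride conversion (deoxyfluorination with cyanuric fluoride) is mild enough to leave the enone and the γ-stereocentre alone.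

**Step 5**
Reactants: 8 tiglic aldehyde [(E)-2-methylbut-2-enal]
Product: 9 (E)-2-methyl-1-(trimethylsilyloxy)buta-1,3-diene
Conditions: TMSOTf, Et3N, Et2O, 0 °C
Reagents that add atoms: trimethylsilyl triflate, C[Si](C)(C)OS(=O)(=O)C(F)(F)F
Why: Soft enolisation (γ-deprotonation and O-silylation of the enal) gives the 1-siloxydiene; no stereocentre, and the enol ether geometry is irrelevant because that carbon ends up sp2.

**Step 6 (key step)**
Reactants: 7 (2E,4S)-4,8-dimethyl-6-oxonona-2,7-dienoyl fluoride; 9 (E)-2-methyl-1-(trimethylsilyloxy)buta-1,3-diene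
Product: 11 α-turmerone, (6S)-2-methyl-6-[(1R)-4-methylcyclohexa-2,4-dien-1-yl]hept-2-en-4-one, via cis-fused bicyclic β-lactone 10 (not isolated)
Conditions: chiral aminoindanol-derived N-mesityl triazolium salt (10 mol%), KHMDS (10 mol%), THF, −78 °C → rt (CO2 evolves)
Reagents that add atoms: none
Why: Proposed new method: the carbene converts 7 into an α,β-unsaturated acyl azolium whose fluoride desilylates 9, the dienolate γ-carbon (C5) adds to the azolium β-carbon (C6) on the face left open by the chiral carbene so that C6 is set R next to the existing 7S centre, the azolium enolate (C1) then closes the carbocycle by aldol addition to the aldehyde (C2) and the alkoxide acylates itself to the fused β-lactone 10 (two rings in one operation, carbene released), which loses CO2 on warming to give the C1=C2–C3=C4 diene; the closest known reaction type is the NHC-catalysed (4+2) annulation/decarboxylation of α,β-unsaturated acyl fluorides with TMS dienol ethers, extended here to an aldehyde-derived dienol ether and a γ-branched, enone-bearing acyl fluoride under catalyst control.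

**Step 7**
Reactants: 11 α-turmerone
Product: 12 α-turmerone C3–C4 epoxide (epoxide on the methyl-bearing ring alkene, oxygen on the ring face opposite to the C6 side chain; C1=C2 retained)
Conditions: mCPBA (1.0 equiv), CH2Cl2/sat. aq. NaHCO3, 0 °C; used directly
Reagents that add atoms: mCPBA, O=C(OO)c1cccc(Cl)c1
Why: Prilezhaev epoxidation takes the trisubstituted, most electron-rich alkene of the diene (the enone alkene is inert) from the face anti to the quasi-axial C6 side chain, setting C3 and C4 with the oxygen trans to the side chain (moderate ratio expected; the minor isomer is removed after step 8).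

**Step 8**
Reactants: 12 α-turmerone C3–C4 epoxide; 13 vanillin
Product: 14 4-{[(1R,4S,6R)-4-hydroxy-3-methyl-6-[(2S)-6-methyl-4-oxohept-5-en-2-yl]cyclohex-2-en-1-yl]oxy}-3-methoxybenzaldehyde
Conditions: Pd2(dba)3·CHCl3 (2.5 mol%), PPh3 (10 mol%), THF, 0 °C → rt
Reagents that add atoms: none
Why: Pd(0)-catalysed allylic substitution of a cyclic vinyl epoxide (Tsuji–Trost): ionisation at C3 with inversion gives a π-allyl/alkoxide pair that deprotonates vanillin, and the phenoxide attacks the unsubstituted terminus C1 anti to Pd (net double inversion), so ArO is cis to the C4–OH and trans to the side chain, setting C1 as R.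

**Step 9**
Reactants: 15 4-hydroxybenzaldehyde; 16 acetylacetone (3 equiv)
Product: 17 (E)-6-(4-hydroxyphenyl)hex-5-ene-2,4-dione
Conditions: B2O3, B(OBu)3, n-BuNH2, EtOAc, 70 °C; then 0.5 M HCl, 50 °C
Reagents that add atoms: none
Why: Pabon boron-templated aldol condensation, in which boron chelation blocks the central carbon of excess acetylacetone so that one terminal methyl condenses to the E-styryl diketone; no stereocentre.

**Step 10**
Reactants: 14 aryl aldehyde; 17 (E)-6-(4-hydroxyphenyl)hex-5-ene-2,4-dione
Product: 18 demethoxybisabolocurcumin ether (target)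
Conditions: B2O3, B(OBu)3, n-BuNH2 (0.2 equiv), EtOAc–DMF, 70 °C; then 10% aq. AcOH, rt
Reagents that add atoms: none
Why: Second Pabon boron-templated aldol condensation: the boron chelate of 17 reacts only at its remaining methyl with aldehyde 14 to give the E-alkene, and the mild acetic acid hydrolysis spares the allylic aryl ether, the allylic alcohol and all four stereocentres.

**Compound list**
1 | mesityl oxide | CC(=O)C=C(C)C | starting material
2 | 4-methyl-2-(trimethylsilyloxy)penta-1,3-diene | C=C(O[Si](C)(C)C)C=C(C)C | intermediate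
3 | (E)-but-2-en-1-yl methyl carbonate | C/C=C/COC(=O)OC | starting material
4 | (6S)-2,6-dimethylocta-2,7-dien-4-one | C=C[C@@H](C)CC(=O)C=C(C)C | intermediate
5 | acrylic acid | C=CC(=O)O | starting material
6 | (2E,4S)-4,8-dimethyl-6-oxonona-2,7-dienoic acid | OC(=O)/C=C/[C@@H](C)CC(=O)C=C(C)C | intermediate
7 | (2E,4S)-4,8-dimethyl-6-oxonona-2,7-dienoyl fluoride | O=C(F)/C=C/[C@@H](C)CC(=O)C=C(C)C | intermediate
8 | tiglic aldehyde | C/C=C(\C)C=O | starting material
9 | (E)-2-methyl-1-(trimethylsilyloxy)buta-1,3-diene | C=C/C(C)=C/O[Si](C)(C)C | intermediate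
10 | cis-fused 5-methyl-2-[(2S)-6-methyl-4-oxohept-5-en-2-yl]-7-oxabicyclo[4.2.0]oct-4-en-8-one (lactone carbonyl trans to the side chain) | O=C1O[C@H]2C(C)=CC[C@H]([C@@H](C)CC(=O)C=C(C)C)[C@@H]12 | intermediate
11 | α-turmerone, (6S)-2-methyl-6-[(1R)-4-methylcyclohexa-2,4-dien-1-yl]hept-2-en-4-one | C1=CC(C)=CC[C@@H]1[C@@H](C)CC(=O)C=C(C)C | intermediate
12 | α-turmerone C3–C4 epoxide, oxygen trans to the side chain | C1=C[C@@]2(C)O[C@H]2C[C@@H]1[C@@H](C)CC(=O)C=C(C)C | intermediate
13 | vanillin | COc1cc(C=O)ccc1O | starting material
14 | 4-{[(1R,4S,6R)-4-hydroxy-3-methyl-6-[(2S)-6-methyl-4-oxohept-5-en-2-yl]cyclohex-2-en-1-yl]oxy}-3-methoxybenzaldehyde | COc1cc(C=O)ccc1O[C@H]1C=C(C)[C@@H](O)C[C@@H]1[C@@H](C)CC(=O)C=C(C)C | intermediate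
15 | 4-hydroxybenzaldehyde | O=Cc1ccc(O)cc1 | starting material
16 | acetylacetone | CC(=O)CC(C)=O | starting material
17 | (E)-6-(4-hydroxyphenyl)hex-5-ene-2,4-dione (drawn as diketone; exists as enol) | CC(=O)CC(=O)/C=C/c1ccc(O)cc1 | intermediate
18 | demethoxybisabolocurcumin ether | COc1cc(/C=C/C(O)=C/C(=O)/C=C/c2ccc(O)cc2)ccc1O[C@H]1C=C(C)[C@@H](O)C[C@@H]1[C@@H](C)CC(=O)C=C(C)C | target

**Step count**
Total: 10 steps. Longest linear sequence: 8 steps (1, 2, 3, 4, 6, 7, 8, 10).

**Three steps most likely to fail, with fallbacks**

Step 6 (annulation). The risks are catalyst control at C6 next to the small existing centre, γ-deprotonation of the acyl azolium (epimerisation at C7), and the untested aldehyde-derived dienol ether. The fallback sets out from acid 6 and replaces the organocatalytic annulation by a Lewis-acid Diels–Alder reaction. Acid 6 is converted (PivCl, Et3N, LiCl, oxazolidin-2-one) into the N-enoyl oxazolidinone F1. A [Cu(t-Bu-box)](SbF6)2-catalysed endo Diels–Alder reaction of F1 with diene 9 (catalyst antipode chosen for 6R; the 1-siloxy group directs the "ortho" regiochemistry) gives the silyloxy cycloadduct F2. LiOH in THF–water removes the oxazolidinone, the silyl ether falls off on acidic work-up, and the cis-β-hydroxy acid F3 results. Lactonisation with PhSO2Cl/pyridine returns to the route at β-lactone 10, which loses CO2 to 11 as before.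

Step 8 (Pd etherification, together with the facial ratio of step 7 that feeds it). The risks are β-hydride elimination and aromatisation of the π-allyl intermediate, ionisation on the hindered face, and an inseparable epoxide diastereomer. The fallback sets out from diene 11, avoids both the epoxide and the π-allyl chemistry, and comes back at aldehyde 14. Photooxygenation (O2, TPP, hν, CH2Cl2, −20 °C) adds singlet oxygen across C1/C4 anti to the side chain to give the endoperoxide F4. Thiourea in MeOH reduces it to the cis-1,4-diol F5. TBSCl/imidazole at low temperature silylates the less hindered C4–OH, which is flanked by CH2, to give the mono-silyl ether F6 (regiochemistry to be confirmed; isomers separable). KHMDS and then 4-fluoro-3-methoxybenzaldehyde arylate the C1 alkoxide by SNAr with retention (the C1–O bond is never broken) to give the silyl-protected aryl ether F7. Buffered TBAF then gives 14.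

Step 10 (final Pabon condensation). The risks are scrambling to symmetrical curcuminoids, amine addition to the side-chain enone, and loss of the allylic aryl ether on hydrolysis, all on the most valuable intermediate. The fallback sets out from aldehyde 14 and inverts the order of the two C=C-forming condensations. 14 is first condensed with a large excess of the boron chelate of cheap acetylacetone 16 to give its own half-curcuminoid, the bisabolyl feruloylacetone F8. F8 is then condensed with an excess of cheap 4-hydroxybenzaldehyde 15, which returns to the route at target 18.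

**Further compounds**
F1 | step 6 | 3-[(2E,4S)-4,8-dimethyl-6-oxonona-2,7-dienoyl]oxazolidin-2-one | O=C1OCCN1C(=O)/C=C/[C@@H](C)CC(=O)C=C(C)C
F2 | step 6 | endo Diels–Alder adduct: C1 acyl oxazolidinone and C2 OTMS cis, both trans to the C6 side chain, C3(Me)=C4 | C[Si](C)(C)O[C@H]1C(C)=CC[C@H]([C@@H](C)CC(=O)C=C(C)C)[C@H]1C(=O)N2CCOC2=O
F3 | step 6 | cis-2-hydroxy-3-methyl-6-[(2S)-6-methyl-4-oxohept-5-en-2-yl]cyclohex-3-ene-1-carboxylic acid (OH and CO2H trans to the side chain) | O[C@H]1C(C)=CC[C@H]([C@@H](C)CC(=O)C=C(C)C)[C@H]1C(=O)O
F4 | step 8 | α-turmerone 1,4-endoperoxide (O–O bridge across C1/C4, anti to the side chain) | [C@@H]12C=C(C)[C@@H](OO1)C[C@@H]2[C@@H](C)CC(=O)C=C(C)C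
F5 | step 8 | cis-1,4-diol (C1–OH and C4–OH cis, both trans to the side chain) | O[C@H]1C=C(C)[C@@H](O)C[C@@H]1[C@@H](C)CC(=O)C=C(C)C
F6 | step 8 | C4-O-TBS mono-silyl ether of the cis-diol (C1–OH free) | O[C@H]1C=C(C)[C@@H](O[Si](C)(C)C(C)(C)C)C[C@@H]1[C@@H](C)CC(=O)C=C(C)C
F7 | step 8 | C4-O-TBS ether of aldehyde 14 | COc1cc(C=O)ccc1O[C@H]1C=C(C)[C@@H](O[Si](C)(C)C(C)(C)C)C[C@@H]1[C@@H](C)CC(=O)C=C(C)C
F8 | step 10 | (E)-6-aryl-hex-5-ene-2,4-dione derived from 14 (bisabolyl feruloylacetone) | CC(=O)CC(=O)/C=C/c1ccc(O[C@H]2C=C(C)[C@@H](O)C[C@@H]2[C@@H](C)CC(=O)C=C(C)C)c(OC)c1
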